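The methylene bridge is cut first, giving ring A as aspidinol and ring B as acetylfilicinic acid; ring A is then traced to an aryne. With ring A numbered from the butanoyl-bearing carbon (C1), the key step exploits the adjacent pair C1–acyl and C6–OH: 3,5-dimethoxy-4-methylbenzyne, released by CsF from a 2-(trimethylsilyl)aryl triflate, inserts into the C–O bond of butanoic acid, forming the C6–O and C1–C(=O) bonds in one operation with the regiochemistry steered by the methoxy group next to the triple bond. The precursor comes from symmetric 3,5-dimethoxy-4-methylphenol; the bridge is formed last by ortho-quinone methide alkylation.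

Key step: step 4

Remark: the target has no stereocentre. Ring A is numbered C1 (butanoyl), C2 (OH), C3 (CH3), C4 (OCH3), C5 (CH2 bridge), C6 (OH) throughout, and ring B is handled as the dienol tautomer written in the target SMILES.

**Step 1**
Reactants: 1 2,6-dimethoxytoluene
Product: 3 3,5-dimethoxy-4-methylphenol, via aryl pinacol boronate 2 (not isolated)
Conditions: [Ir(OMe)(cod)]2 (cat.), dtbpy (cat.), B2pin2 (1.0 equiv), THF, 80 °C; then aq. KHSO5, acetone, rt
Reagents that add atoms: bis(pinacolato)diboron, CC1(C)OB(OC1(C)C)B1OC(C)(C)C(C)(C)O1 (boron only in intermediate 2); potassium peroxymonosulfate, [K+].[O-]S(=O)(=O)OO (phenol oxygen)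
Why: Sterically governed iridium-catalysed C–H borylation should take the one ring C–H with no ortho substituent (para to the methyl group), and oxidation of the C–B bond of 2 by peroxymonosulfate should then give the phenol at the same carbon (one-pot C–H borylation/oxidation).

**Step 2**
Reactants: 3 3,5-dimethoxy-4-methylphenol
Product: 4 2-bromo-3,5-dimethoxy-4-methylphenol
Conditions: NBS (1.0 equiv), CH2Cl2, −78 to 0 °C
Reagents that add atoms: N-bromosuccinimide, O=C1CCC(=O)N1Br
Why: Electrophilic aromatic bromination, in which the two positions ortho to the hydroxyl are equivalent by symmetry and the para position is blocked by the methyl group, so one equivalent of NBS at low temperature should give a single monobromide.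

**Step 3**
Reactants: 4 2-bromo-3,5-dimethoxy-4-methylphenol
Product: 7 3,5-dimethoxy-4-methyl-2-(trimethylsilyl)phenyl trifluoromethanesulfonate, via aryl trimethylsilyl ether 5 (not isolated), via lithium 2-silylphenoxide 6 (not isolated)
Conditions: HMDS, THF, 70 °C, then volatiles removed; n-BuLi, THF, −100 to −78 °C; Tf2O, −100 °C to rt
Reagents that add atoms: hexamethyldisilazane, C[Si](C)(C)N[Si](C)(C)C; trifluoromethanesulfonic anhydride, O=S(=O)(OS(=O)(=O)C(F)(F)F)C(F)(F)F
Why: Established one-flask entry to ortho-silylaryl triflates by O-silylation, bromine–lithium exchange, 1,3-shift of silicon from oxygen to carbon (retro-Brook rearrangement) and O-triflation of lithium phenoxide 6, with the bromine atom fixing the position of silicon between the two oxygenated carbons.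

**Step 4**
Reactants: 7 3,5-dimethoxy-4-methyl-2-(trimethylsilyl)phenyl trifluoromethanesulfonate; 8 butanoic acid
Product: 10 1-(6-hydroxy-2,4-dimethoxy-3-methylphenyl)butan-1-one, via 3,5-dimethoxy-4-methylbenzyne 9 (not isolated)
Conditions: CsF (4 equiv), THF, 125 °C, sealed tube
Reagents that add atoms: none
Why: Fluoride attacks silicon and triflate leaves, giving aryne 9 whose triple bond joins the former C–OTf and C–Si carbons; butanoate (from 8 and CsF) adds through oxygen to the aryne carbon distal to the flanking methoxy group, and the aryl anion left ortho to that methoxy group attacks the adjacent ester carbonyl to give a four-membered alkoxide that opens to the ketone and a phenoxide. The closest known reaction type is the formal insertion of arynes, generated from 2-(trimethylsilyl)aryl triflates and CsF, into the C–O bond of carboxylic acids to give ortho-hydroxyaryl ketones. No ring is closed in the product and no stereocentre is created. The step needs regioselective addition to the unsymmetrical aryne, which the inductively withdrawing methoxy group next to the triple bond secures by distorting the aryne and stabilising negative charge on the neighbouring carbon. It also needs acyl transfer to outrun protonation of the aryl anion, which the excess of CsF, the absence of other proton sources and the high temperature should favour.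

**Step 5**
Reactants: 10 1-(6-hydroxy-2,4-dimethoxy-3-methylphenyl)butan-1-one
Product: 11 1-(2,6-dihydroxy-4-methoxy-3-methylphenyl)butan-1-one (aspidinol)
Conditions: BCl3 (3 equiv), CH2Cl2, −78 °C to rt; aqueous work-up
Reagents that add atoms: none
Why: Chelation-assisted Lewis-acid ether cleavage, in which BCl3 should remove only the methyl group of the C2 ether, which sits ortho to the ketone and is twisted out of the ring plane by its two ortho neighbours, while the C4 ether para to the ketone should survive.

**Step 6**
Reactants: 11 1-(2,6-dihydroxy-4-methoxy-3-methylphenyl)butan-1-one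
Product: 12 1-{3-[(dimethylamino)methyl]-2,6-dihydroxy-4-methoxy-5-methylphenyl}butan-1-one
Conditions: [CH2=NMe2]I, K2CO3, CH2Cl2, 0 °C to rt
Reagents that add atoms: N,N-dimethylmethyleneiminium iodide, C=[N+](C)C.[I-]
Why: Mannich aminomethylation (electrophilic aromatic substitution by a preformed iminium ion) can take place only at C5, the single unsubstituted ring carbon, which is activated by the ortho C6 hydroxyl and the para C2 hydroxyl, and the mild conditions should keep the product from ionising.

**Step 7**
Reactants: 13 2,4,6-trihydroxyacetophenone
Product: 14 2-acetyl-3,5-dihydroxy-4,4-dimethylcyclohexa-2,5-dien-1-one (acetylfilicinic acid)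
Conditions: NaOMe (3 equiv), MeI (2.2 equiv), MeOH, 0 °C to rt; then aq. HCl
Reagents that add atoms: iodomethane, CI
Why: Base-mediated dearomatising C-methylation of the phloroglucinol nucleus, the classical entry to acylfilicinic acids, in which the first C-methyl group raises the nucleophilicity of its own ring carbon so that about two equivalents of MeI should place both methyl groups on one carbon, and the strongly acidic triketone should be separable from aromatic by-products by bicarbonate extraction.

**Step 8**
Reactants: 12 1-{3-[(dimethylamino)methyl]-2,6-dihydroxy-4-methoxy-5-methylphenyl}butan-1-one; 14 2-acetyl-3,5-dihydroxy-4,4-dimethylcyclohexa-2,5-dien-1-one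
Product: 16 2-acetyl-6-[(3-butanoyl-2,4-dihydroxy-6-methoxy-5-methylphenyl)methyl]-3,5-dihydroxy-4,4-dimethylcyclohexa-2,5-dien-1-one, via ortho-quinone methide 15 (not isolated)
Conditions: 1,4-dioxane, 100 °C, N2 stream; dilute aq. HCl work-up
Reagents that add atoms: none
Why: Heating should expel dimethylamine from 12 to give ortho-quinone methide 15, which should be trapped by Michael addition of the only C–H ring carbon of the vinylogous acid 14 (C6 of ring B), and since ring A has no free position left the quinone methide cannot condense with its own precursor.

**Compound list**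
1 | 2,6-dimethoxytoluene | COc1cccc(OC)c1C | starting material
2 | 2-(3,5-dimethoxy-4-methylphenyl)-4,4,5,5-tetramethyl-1,3,2-dioxaborolane | COc1cc(B2OC(C)(C)C(C)(C)O2)cc(OC)c1C | intermediate
3 | 3,5-dimethoxy-4-methylphenol | COc1cc(O)cc(OC)c1C | intermediate
4 | 2-bromo-3,5-dimethoxy-4-methylphenol | COc1cc(O)c(Br)c(OC)c1C | intermediate
5 | (2-bromo-3,5-dimethoxy-4-methylphenoxy)trimethylsilane | COc1cc(O[Si](C)(C)C)c(Br)c(OC)c1C | intermediate
6 | lithium 3,5-dimethoxy-4-methyl-2-(trimethylsilyl)phenoxide | [Li+].[O-]c1cc(OC)c(C)c(OC)c1[Si](C)(C)C | intermediate
7 | 3,5-dimethoxy-4-methyl-2-(trimethylsilyl)phenyl trifluoromethanesulfonate | COc1cc(OS(=O)(=O)C(F)(F)F)c([Si](C)(C)C)c(OC)c1C | intermediate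
8 | butanoic acid | CCCC(=O)O | starting material
9 | 3,5-dimethoxy-4-methylbenzyne (1,2-didehydro-3,5-dimethoxy-4-methylbenzene) | COC1=C(C)C(OC)=CC#C1 | intermediate
10 | 1-(6-hydroxy-2,4-dimethoxy-3-methylphenyl)butan-1-one | CCCC(=O)c1c(OC)c(C)c(OC)cc1O | intermediate
11 | 1-(2,6-dihydroxy-4-methoxy-3-methylphenyl)butan-1-one (aspidinol) | CCCC(=O)c1c(O)c(C)c(OC)cc1O | intermediate
12 | 1-{3-[(dimethylamino)methyl]-2,6-dihydroxy-4-methoxy-5-methylphenyl}butan-1-one | CCCC(=O)c1c(O)c(C)c(OC)c(CN(C)C)c1O | intermediate
13 | 2,4,6-trihydroxyacetophenone | CC(=O)c1c(O)cc(O)cc1O | starting material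
14 | 2-acetyl-3,5-dihydroxy-4,4-dimethylcyclohexa-2,5-dien-1-one (acetylfilicinic acid) | CC(=O)C1=C(O)C(C)(C)C(O)=CC1=O | intermediate
15 | 2-butanoyl-3-hydroxy-5-methoxy-4-methyl-6-methylidenecyclohexa-2,4-dien-1-one | CCCC(=O)C1=C(O)C(C)=C(OC)C(=C)C1=O | intermediate
16 | 2-acetyl-6-[(3-butanoyl-2,4-dihydroxy-6-methoxy-5-methylphenyl)methyl]-3,5-dihydroxy-4,4-dimethylcyclohexa-2,5-dien-1-one | CCCC(=O)c1c(O)c(C)c(OC)c(CC2=C(O)C(C)(C)C(O)=C(C(C)=O)C2=O)c1O | target

Total step count: 8. Longest linear sequence: 7 steps (steps 1 to 6, then step 8); step 7 is a one-step side branch.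

**Steps most likely to fail**

Step 4. The aryl anion may be protonated before it reaches the ester carbonyl (net O-arylation instead of insertion), the product phenoxide may be arylated by a second aryne, or regiocontrol of the addition may erode. The fallback introduces the acyl group by electrophilic chemistry. It sets out from 3, which would be esterified with butanoic anhydride (DMAP cat., pyridine, CH2Cl2, rt) to 3,5-dimethoxy-4-methylphenyl butanoate F1. A Lewis-acid Fries rearrangement (TiCl4, CH2Cl2, rt) should then move the acyl group to one of the two equivalent ortho carbons, the para carbon being blocked, and the route is rejoined at 10.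

Step 8. Expulsion of dimethylamine may be slow or reversible, and the amine may transfer the CH2 unit between the two rings, scrambling the bridge into symmetrical dimers. The fallback replaces the Mannich base by an acid-ionisable benzylic alcohol. It sets out from 11, which would be formylated at C5 (Cl2CHOMe, TiCl4, CH2Cl2, 0 °C, Rieche formylation) to 3-butanoyl-2,4-dihydroxy-6-methoxy-5-methylbenzaldehyde F2. Reduction of the aldehyde (NaBH4, THF/MeOH, 0 °C), with the doubly hydrogen-bonded ketone expected to survive, would give 1-[2,6-dihydroxy-3-(hydroxymethyl)-4-methoxy-5-methylphenyl]butan-1-one F3. Condensation of this alcohol with 14 under catalytic p-TsOH at rt, again through 15, comes back to the route at 16.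

Step 5. Demethylation may stall once the C6 oxygen is bound to boron and chelates the carbonyl, or it may spread to the C4 ether. The fallback gives up selective cleavage for full cleavage followed by selective re-methylation. It sets out from 10, which with excess BBr3 (CH2Cl2, −78 °C to rt) would give 1-(2,4,6-trihydroxy-3-methylphenyl)butan-1-one F4. One equivalent of Me2SO4 with K2CO3 in acetone at rt should then methylate the C4 hydroxyl, the only one not hydrogen-bonded to the ketone, and the route is rejoined at 11.

**Further compounds**
F1 | step 4 | 3,5-dimethoxy-4-methylphenyl butanoate | CCCC(=O)Oc1cc(OC)c(C)c(OC)c1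
F2 | step 8 | 3-butanoyl-2,4-dihydroxy-6-methoxy-5-methylbenzaldehyde | CCCC(=O)c1c(O)c(C)c(OC)c(C=O)c1O
F3 | step 8 | 1-[2,6-dihydroxy-3-(hydroxymethyl)-4-methoxy-5-methylphenyl]butan-1-one | CCCC(=O)c1c(O)c(C)c(OC)c(CO)c1O
F4 | step 5 | 1-(2,4,6-trihydroxy-3-methylphenyl)butan-1-one | CCCC(=O)c1c(O)c(C)c(O)cc1O
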